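I decide to reckon these flasks by hand, as two fractions multiplied, so that each step can be checked against the readings.

the same everywhere: left-handed substrate 0.40 M; right-handed substrate 0.40 M
- oak: reagent 1.6 M; free catalyst 1.1 mM; temperature 89 °C; run made earlier
- elm: reagent 1.6 M; free catalyst 3.5 mM; temperature 108 °C; run made earlier
- green: reagent 1.60 M; free catalyst 4.0 mM; temperature 80 °C; time 30 min
- blue: reagent 1.60 M; free catalyst 4.0 mM; temperature 115 °C; time 30 min
- ochre: reagent 1.60 M; free catalyst 4.0 mM; temperature 100 °C; time 30 min
- grey: reagent 1.60 M; free catalyst 1.8 mM; temperature 80 °C; time 30 min
- violet: reagent 1.60 M; free catalyst 1.8 mM; temperature 100 °C; time 30 min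
- amber: reagent 1.60 M; free catalyst 1.8 mM; temperature 115 °C; time 30 min

| oak: time / min | oak: left-handed product / % | elm: time / min | elm: left-handed product / % |
|---|---|---|---|
| 2.50 | 17.9 | 1.50 | 42.6 |
| 4.00 | 23.5 | 2.50 | 54.1 |
| 6.00 | 30.5 | 4.00 | 62.4 |
| 10.0 | 38.9 | 6.00 | 69.5 |
| 15.0 | 45.2 | 10.0 | 76.0 |
| 25.0 | 52.7 | 15.0 | 78.7 |
| 30.0 | 54.1 | 20.0 | 78.8 |

(readings scatter by 0.5 percentage points)

- all flasks from highest to lowest amount of left-handed product, in percent of the left-handed substrate and right-handed substrate together charged, at 30 min (green / blue / ochre / grey / violet / amber)
- the amount of left-handed product, in percent of the left-handed substrate and right-handed substrate together charged of the flask you put first, at 30 min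
- the amount of left-handed product, in percent of the left-handed substrate and right-handed substrate together charged of the flask you put last, at 30 min

- free catalyst is single-handed; left-handed substrate and right-handed substrate are mirror images of each other, charged as a racemate, each of them at the stated concentration

Elm's 78.8 % lies above the left-handed half of the charge, so right-handed substrate must be turning into left-handed substrate and feeding the product, a dynamic kinetic resolution. Elm also stands still, at 78.7 % and then 78.8 %, with 21.2 % of the charge not turned into left-handed product, so I take this stop as the end of the catalyst's working life. Elm's catalyst budget, the logarithm of one over the fraction unconverted at the stop, per unit of catalyst charged, is 0.443 /mM. Oak is still creeping, so its last reading gives a floor of 0.708 /mM.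

The second fraction is for racemisation, which the readings don't show directly, so I use a rough stand-in for its rate. I divide each run's mid-course slope by the unconverted fraction, which gives 0.0322 /min for oak and 0.133 /min for elm. From oak to elm this stand-in rises by a factor of 4.13, but elm also holds 3.18 times oak's catalyst, so that factor is not heat's alone and I carry it only as a guess. The budget, already taken per unit of catalyst, falls by a factor of 1.60 from oak's floor to elm.

Interpolating logarithms in temperature, the budget is 0.884 /mM at 80 °C, 0.540 /mM at 100 °C and 0.373 /mM at 115 °C. My estimated racemisation fraction, the left-handed half plus what the stand-in puts across by 30 min, is 69.5 %, 94.4 % and 99.9 % at those temperatures.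

Taking the lesser fraction ties green and grey at 69.5 %, and that is the weak link, because grey's budget fraction of 79.6 % stands close above it. Both act on one pool, so I multiply instead. That gives ochre 83.5 %, blue 77.5 %, green 67.4 %, violet 58.7 %, grey 55.3 % and amber 48.9 %. 

The forecast, which differs from my reckoning, gives green > ochre > blue > grey > violet > amber, with 90 % and 50 %: “Heat therefore costs total turnover”.

The flask gives ochre > blue > green > violet > grey > amber, with 84.7 % and 57.9 %.

    reagent + free catalyst + right-handed substrate → free catalyst + right-handed product (k = 0.0350 /M²/s, Ea = 41.0 kJ/mol)
    left-handed substrate ⇌ right-handed substrate (k = 0.00320 /s, Ea = 101 kJ/mol)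
    reagent + free catalyst → spent catalyst (k = 0.00200 /M/s, Ea = 77.0 kJ/mol)
    reagent + free catalyst + left-handed substrate → free catalyst + left-handed product (k = 3.10 /M²/s, Ea = 49.0 kJ/mol)
    (constants at 100 °C)

Ochre stands at 84.7 % against my 83.5 %, and amber at 57.9 % against my 48.9 %, a gap of 9.0 percentage points. Now take the neighbour of amber charged with 7.20 mM of free catalyst, all else held. The same budget and racemisation fraction give 93.1 %. That flask holds 91.3 % of left-handed product at 30 min, with 1.98 % of right-handed product beside it.

The readings are simulated on assumed constants; scatter was added.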